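## Retrosynthetic overview

1. Target ⇐ double O-debenzylation ⇐ tetrahydrofuran, closed last by benzylic C2–O etherification of an open-chain triol.
2. Triol ⇐ one-pot three-component union on (5S)-5-(menthyloxy)furan-2(5H)-one: the lithiated 1,3-dithiane of the complete dihydrobenzofuran (a masked acyl anion) adds 1,4 and forms the ArCH2–C4 bond; the enolate is trapped by O-benzylisovanillin (C3–C2 bond); the dithiane is later reduced to CH2.
3. Dihydrobenzofuran (first ring made) ⇐ Parham cyclisation: an aryllithium opens a pendant epoxide 5-exo with inversion (C3–C3a bond).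
4. Bromoaryl ether epoxide ⇐ Sharpless epoxy alcohol of O-benzylconiferyl alcohol, opened at the benzylic carbon by a 2-bromophenol that already carries the dithiane.
5. Ring order: oxirane → dihydrobenzofuran → (auxiliary butenolide consumed) → tetrahydrofuran.

Assumption: ring A is the 3-hydroxy-4-methoxyphenyl on the tetrahydrofuran, ring B the benzo ring of the dihydrobenzofuran, ring C its 4-hydroxy-3-methoxyphenyl; 4-bromo-3,5-dimethoxybenzaldehyde, 5-hydroxyfuran-2(5H)-one and (+)-menthol are taken as catalogue chemicals.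

## Route

Step 1
Reactants: 1 4-bromo-3,5-dimethoxybenzaldehyde; 2 propane-1,3-dithiol
Product: 3 2-(4-bromo-3,5-dimethoxyphenyl)-1,3-dithiane
Conditions: BF3·OEt2 (0.2 equiv), CH2Cl2, 0 °C → rt
Reagents that add atoms: none
Why: Lewis acid-catalysed dithioacetalisation of an aryl aldehyde; the dithiane protects the aldehyde through the ring B chemistry and is the later Corey–Seebach handle.

Step 2
Reactants: 3 2-(4-bromo-3,5-dimethoxyphenyl)-1,3-dithiane
Product: 4 2-bromo-5-(1,3-dithian-2-yl)-3-methoxyphenol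
Conditions: NaSEt (3 equiv), DMF, 110 °C; aq. HCl work-up
Reagents that add atoms: none
Why: SN2 O-demethylation by thiolate; the two methoxy groups are equivalent and the phenoxide formed suppresses a second cleavage, so one mono-phenol results.

Step 3
Reactants: 5 4-(benzyloxy)-3-methoxybenzaldehyde; 6 ethyl (triphenylphosphoranylidene)acetate
Product: 7 ethyl (2E)-3-[4-(benzyloxy)-3-methoxyphenyl]prop-2-enoate
Conditions: toluene, 80 °C
Reagents that add atoms: none
Why: Wittig olefination with a stabilised ylide, which gives the E-cinnamate.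

Step 4
Reactants: 7 ethyl (2E)-3-[4-(benzyloxy)-3-methoxyphenyl]prop-2-enoate
Product: 8 (2E)-3-[4-(benzyloxy)-3-methoxyphenyl]prop-2-en-1-ol
Conditions: i-Bu2AlH (2.3 equiv), CH2Cl2, −78 °C; aq. KNaC4H4O6 work-up
Reagents that add atoms: none
Why: 1,2-hydride reduction of the enoate to the allylic alcohol with the alkene untouched.

Step 5
Reactants: 8 (2E)-3-[4-(benzyloxy)-3-methoxyphenyl]prop-2-en-1-ol
Product: 9 [(2S,3S)-3-[4-(benzyloxy)-3-methoxyphenyl]oxiran-2-yl]methanol
Conditions: Ti(OiPr)4 (10 mol%), L-(+)-diisopropyl tartrate (12 mol%), t-BuOOH (2 equiv, in decane), 4 Å MS, CH2Cl2, −20 °C; basic work-up, used crude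
Reagents that add atoms: tert-butyl hydroperoxide, CC(C)(C)OO
Why: Katsuki–Sharpless asymmetric epoxidation; the L-(+)-tartrate–titanium complex delivers oxygen to the face of the E-allylic alcohol that gives the trans (2S,3S)-epoxy alcohol.

Step 6
Reactants: 9 [(2S,3S)-3-[4-(benzyloxy)-3-methoxyphenyl]oxiran-2-yl]methanol; 4 2-bromo-5-(1,3-dithian-2-yl)-3-methoxyphenol
Product: 10 (2S,3R)-3-[4-(benzyloxy)-3-methoxyphenyl]-3-[2-bromo-5-(1,3-dithian-2-yl)-3-methoxyphenoxy]propane-1,2-diol
Conditions: 4 (1.1 equiv), NaOH (0.2 equiv), dioxane–H2O (1:1), 60 °C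
Reagents that add atoms: none
Why: base-catalysed phenoxide opening of the 2,3-epoxy alcohol at the aryl-activated benzylic carbon (SN2, inversion), which fixes the future C2 of the dihydrobenzofuran (3R in 10).

Step 7
Reactants: 10 (2S,3R)-3-[4-(benzyloxy)-3-methoxyphenyl]-3-[2-bromo-5-(1,3-dithian-2-yl)-3-methoxyphenoxy]propane-1,2-diol
Product: 12 (2S)-2-[(R)-[4-(benzyloxy)-3-methoxyphenyl][2-bromo-5-(1,3-dithian-2-yl)-3-methoxyphenoxy]methyl]oxirane, via primary tosylate 11 (not isolated)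
Conditions: NaH (2.2 equiv), N-tosylimidazole (1.05 equiv), THF, 0 °C → rt
Reagents that add atoms: none
Why: primary-selective sulfonylation then intramolecular Williamson closure by the neighbouring alkoxide (Fraser-Reid diol-to-epoxide protocol); the secondary C–O bond is not broken, so its configuration is retained.

Step 8
Reactants: 12 (2S)-2-[(R)-[4-(benzyloxy)-3-methoxyphenyl][2-bromo-5-(1,3-dithian-2-yl)-3-methoxyphenoxy]methyl]oxirane
Product: 14 [(2S,3R)-2-[4-(benzyloxy)-3-methoxyphenyl]-6-(1,3-dithian-2-yl)-4-methoxy-2,3-dihydro-1-benzofuran-3-yl]methanol, via aryllithium 13 (not isolated)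
Conditions: t-BuLi (2.1 equiv), THF, −90 °C → −20 °C; H2O
Reagents that add atoms: none
Why: Parham cyclisation; Br–Li exchange is faster than dithiane deprotonation and the aryllithium opens the epoxide 5-exo-tet at the internal carbon with inversion, which sets C3 and gives the trans (2S,3R) ring.

Step 9
Reactants: 15 5-hydroxyfuran-2(5H)-one (racemic); 16 (+)-menthol [(1S,2R,5S)-5-methyl-2-(propan-2-yl)cyclohexan-1-ol]
Product: 17 (5S)-5-{[(1S,2R,5S)-5-methyl-2-(propan-2-yl)cyclohexyl]oxy}furan-2(5H)-one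
Conditions: camphorsulfonic acid (2 mol%), toluene, reflux (Dean–Stark); crystallisation from petroleum ether, mother liquor re-equilibrated with acid and recrystallised
Reagents that add atoms: none
Why: acid-catalysed acetalisation with crystallisation-induced diastereomer enrichment (Feringa butenolide, enantiomeric series); the (5S) epimer of the (+)-menthyl acetal is the one that crystallises.

Step 10
Reactants: 14 [(2S,3R)-2-[4-(benzyloxy)-3-methoxyphenyl]-6-(1,3-dithian-2-yl)-4-methoxy-2,3-dihydro-1-benzofuran-3-yl]methanol; 17 (5S)-5-(menthyloxy)furan-2(5H)-one; 18 3-(benzyloxy)-4-methoxybenzaldehyde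
Product: 21 (3R,4S,5S)-3-{[3-(benzyloxy)-4-methoxyphenyl](hydroxy)methyl}-4-{2-[(2S,3R)-2-[4-(benzyloxy)-3-methoxyphenyl]-3-(hydroxymethyl)-4-methoxy-2,3-dihydro-1-benzofuran-6-yl]-1,3-dithian-2-yl}-5-{[(1S,2R,5S)-menthyl]oxy}oxolan-2-one (both carbinol epimers), via dilithio dithiane 19 (not isolated), via lithium enolate 20 (not isolated)
Conditions: n-BuLi (2.1 equiv), THF, −78 → −20 °C; 17 (1.05 equiv), −90 °C; then 18 (1.5 equiv), −90 → −78 °C; AcOH
Reagents that add atoms: none
Why: Corey–Seebach dithiane anion (masked acyl anion of the ring B aldehyde) in a Feringa-type tandem conjugate addition–aldol; the carbanion adds to the butenolide β-carbon anti to the menthyloxy group (sets lactone C4, S), the aldehyde enters trans to the new substituent (sets C3, R), and the carbinol centre forms as a mixture that step 13 converges.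

Step 11
Reactants: 21 the aldol lactone from step 10
Product: 22 (2S,3S)-2-{[3-(benzyloxy)-4-methoxyphenyl](hydroxy)methyl}-3-{2-[(2S,3R)-2-[4-(benzyloxy)-3-methoxyphenyl]-3-(hydroxymethyl)-4-methoxy-2,3-dihydro-1-benzofuran-6-yl]-1,3-dithian-2-yl}butane-1,4-diol (both carbinol epimers)
Conditions: LiAlH4 (4 equiv), THF, 0 °C → rt; NaOH/H2O work-up
Reagents that add atoms: none
Why: hydride reduction of the lactone carbonyl and of the acetal carbon (released as an aldehyde with loss of menthol) gives the 1,4-diol without touching the two ring stereocentres.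

Step 12
Reactants: 22 the dithiane tetraol from step 11
Product: 23 (2S,3S)-2-{[3-(benzyloxy)-4-methoxyphenyl](hydroxy)methyl}-3-{[(2S,3R)-2-[4-(benzyloxy)-3-methoxyphenyl]-3-(hydroxymethyl)-4-methoxy-2,3-dihydro-1-benzofuran-6-yl]methyl}butane-1,4-diol (both carbinol epimers)
Conditions: NiCl2·6H2O (10 equiv), NaBH4 (30 equiv), MeOH–THF, 0 °C → rt
Reagents that add atoms: none
Why: nickel boride reductive desulfurisation (Mozingo-type) of the benzylic dithioketal to CH2; benzyl ethers, the benzylic alcohol and the dihydrobenzofuran are expected to survive.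

Step 13
Reactants: 23 the desulfurised tetraol from step 12
Product: 24 {(2R,3S,4S)-2-[3-(benzyloxy)-4-methoxyphenyl]-4-{[(2S,3R)-2-[4-(benzyloxy)-3-methoxyphenyl]-3-(hydroxymethyl)-4-methoxy-2,3-dihydro-1-benzofuran-6-yl]methyl}oxolan-3-yl}methanol
Conditions: camphorsulfonic acid (10 mol%), 4 Å MS, CH2Cl2, 0 °C, about 30 min; Et3N quench
Reagents that add atoms: none
Why: acid-catalysed dehydrative SN1 cycloetherification; the p-methoxy-stabilised benzylic cation is captured 5-exo by the primary hydroxyl on the benzyl-bearing carbon, and both carbinol epimers converge on the 2,3-trans (2R) tetrahydrofuran as in lariciresinol-type closures.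

Step 14
Reactants: 24 the bis-benzyl ether from step 13
Product: 25 {(2R,3S,4S)-2-(3-hydroxy-4-methoxyphenyl)-4-{[(2S,3R)-2-(4-hydroxy-3-methoxyphenyl)-3-(hydroxymethyl)-4-methoxy-2,3-dihydro-1-benzofuran-6-yl]methyl}oxolan-3-yl}methanol (target)
Conditions: H2 (1 atm), 10% Pd/C, EtOAc–MeOH, rt
Reagents that add atoms: none
Why: hydrogenolysis of the two aryl benzyl ethers, which cleave much faster than the hindered cyclic benzylic C–O bonds of the two oxygen rings.

## Compound list

1 | 4-bromo-3,5-dimethoxybenzaldehyde | COc1cc(C=O)cc(OC)c1Br | starting material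
2 | propane-1,3-dithiol | SCCCS | starting material
3 | 2-(4-bromo-3,5-dimethoxyphenyl)-1,3-dithiane | COc1cc(C2SCCCS2)cc(OC)c1Br | intermediate
4 | 2-bromo-5-(1,3-dithian-2-yl)-3-methoxyphenol | COc1cc(C2SCCCS2)cc(O)c1Br | intermediate
5 | 4-(benzyloxy)-3-methoxybenzaldehyde | COc1cc(C=O)ccc1OCc1ccccc1 | starting material
6 | ethyl (triphenylphosphoranylidene)acetate | CCOC(=O)C=P(c1ccccc1)(c1ccccc1)c1ccccc1 | starting material
7 | ethyl (2E)-3-[4-(benzyloxy)-3-methoxyphenyl]prop-2-enoate | CCOC(=O)/C=C/c1ccc(OCc2ccccc2)c(OC)c1 | intermediate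
8 | (2E)-3-[4-(benzyloxy)-3-methoxyphenyl]prop-2-en-1-ol | OC/C=C/c1ccc(OCc2ccccc2)c(OC)c1 | intermediate
9 | [(2S,3S)-3-[4-(benzyloxy)-3-methoxyphenyl]oxiran-2-yl]methanol | OC[C@@H]1O[C@H]1c1ccc(OCc2ccccc2)c(OC)c1 | intermediate
10 | (2S,3R)-3-[4-(benzyloxy)-3-methoxyphenyl]-3-[2-bromo-5-(1,3-dithian-2-yl)-3-methoxyphenoxy]propane-1,2-diol | OC[C@H](O)[C@H](Oc1cc(C2SCCCS2)cc(OC)c1Br)c1ccc(OCc2ccccc2)c(OC)c1 | intermediate
11 | primary mono-tosylate of 10 (not isolated) | Cc1ccc(cc1)S(=O)(=O)OC[C@H](O)[C@H](Oc1cc(C2SCCCS2)cc(OC)c1Br)c1ccc(OCc2ccccc2)c(OC)c1 | intermediate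
12 | (2S)-2-[(R)-[4-(benzyloxy)-3-methoxyphenyl][2-bromo-5-(1,3-dithian-2-yl)-3-methoxyphenoxy]methyl]oxirane | C1O[C@@H]1[C@H](Oc1cc(C2SCCCS2)cc(OC)c1Br)c1ccc(OCc2ccccc2)c(OC)c1 | intermediate
13 | aryllithium from 12, Li in place of Br (not isolated) | C1O[C@@H]1[C@H](Oc1cc(C2SCCCS2)cc(OC)c1[Li])c1ccc(OCc2ccccc2)c(OC)c1 | intermediate
14 | [(2S,3R)-2-[4-(benzyloxy)-3-methoxyphenyl]-6-(1,3-dithian-2-yl)-4-methoxy-2,3-dihydro-1-benzofuran-3-yl]methanol | S1CCCSC1c1cc(OC)c2c(c1)O[C@H](c1ccc(OCc3ccccc3)c(OC)c1)[C@H]2CO | intermediate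
15 | 5-hydroxyfuran-2(5H)-one (racemic) | O=C1C=CC(O)O1 | starting material
16 | (+)-menthol, (1S,2R,5S)-5-methyl-2-(propan-2-yl)cyclohexan-1-ol | O[C@H]1C[C@@H](C)CC[C@@H]1C(C)C | starting material
17 | (5S)-5-{[(1S,2R,5S)-5-methyl-2-(propan-2-yl)cyclohexyl]oxy}furan-2(5H)-one | O=C1C=C[C@@H](O[C@H]2C[C@@H](C)CC[C@@H]2C(C)C)O1 | intermediate
18 | 3-(benzyloxy)-4-methoxybenzaldehyde | COc1ccc(C=O)cc1OCc1ccccc1 | starting material
19 | O,C-dilithio derivative of 14, lithium alkoxide and 2-lithio-1,3-dithiane (not isolated) | S1CCCSC1([Li])c1cc(OC)c2c(c1)O[C@H](c1ccc(OCc3ccccc3)c(OC)c1)[C@H]2CO[Li] | intermediate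
20 | lithium enolate of the (4S,5S) conjugate adduct (not isolated) | [Li]OC=1O[C@H](O[C@H]2C[C@@H](C)CC[C@@H]2C(C)C)[C@@H](C2(SCCCS2)c2cc(OC)c3c(c2)O[C@H](c2ccc(OCc4ccccc4)c(OC)c2)[C@H]3CO[Li])C1 | intermediate
21 | (3R,4S,5S) aldol lactone named in step 10, both carbinol epimers | O=C1O[C@H](O[C@H]2C[C@@H](C)CC[C@@H]2C(C)C)[C@@H](C2(SCCCS2)c2cc(OC)c3c(c2)O[C@H](c2ccc(OCc4ccccc4)c(OC)c2)[C@H]3CO)[C@@H]1C(O)c1ccc(OC)c(OCc2ccccc2)c1 | intermediate
22 | (2S,3S) dithiane tetraol named in step 11, both carbinol epimers | OC[C@@H](C1(SCCCS1)c1cc(OC)c2c(c1)O[C@H](c1ccc(OCc3ccccc3)c(OC)c1)[C@H]2CO)[C@@H](CO)C(O)c1ccc(OC)c(OCc2ccccc2)c1 | intermediate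
23 | (2S,3S) desulfurised tetraol named in step 12, both carbinol epimers | OC[C@@H](Cc1cc(OC)c2c(c1)O[C@H](c1ccc(OCc3ccccc3)c(OC)c1)[C@H]2CO)[C@@H](CO)C(O)c1ccc(OC)c(OCc2ccccc2)c1 | intermediate
24 | bis-benzyl ether of the target named in step 13 | COc1ccc([C@@H]2OC[C@@H](Cc3cc(OC)c4c(c3)O[C@H](c3ccc(OCc5ccccc5)c(OC)c3)[C@H]4CO)[C@H]2CO)cc1OCc1ccccc1 | intermediate
25 | {(2R,3S,4S)-2-(3-hydroxy-4-methoxyphenyl)-4-{[(2S,3R)-2-(4-hydroxy-3-methoxyphenyl)-3-(hydroxymethyl)-4-methoxy-2,3-dihydro-1-benzofuran-6-yl]methyl}oxolan-3-yl}methanol | COc1ccc([C@@H]2OC[C@@H](Cc3cc(OC)c4c(c3)O[C@H](c3ccc(O)c(OC)c3)[C@H]4CO)[C@H]2CO)cc1O | target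

## Count and risks

Total steps: 14. Longest linear sequence: 11 (steps 3, 4, 5, 6, 7, 8, 10, 11, 12, 13, 14, starting from 5).

**Step 10 (three-component union).** The unprotected dianion may be poorly soluble or sluggish, and the aldol trapping of a hindered enolate may be low-yielding or reverse. The fallback sets out from 14 and 17 and comes back at 23. Run only the conjugate addition and quench with a proton source to isolate the Michael lactone F1. Remove sulfur with n-Bu3SnH/AIBN (toluene, 110 °C) to give the benzyl lactone F2. Form its enolate with LDA (2.1 equiv, THF, −78 °C) and add 18 in a separate aldol, trans to the benzyl group, to give the aldol lactone F3. LiAlH4 reduction of F3 then gives 23 directly, so steps 11 and 12 are no longer needed.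

**Step 8 (Parham cyclisation).** The aryllithium may take the dithiane proton before it closes the ring. The fallback sets out from 12 and comes back at 14. It replaces the organolithium by a base-free reductive cross-electrophile cyclisation: NiBr2·glyme/2,2'-bipyridine (10 mol%), Cp2TiCl2 (20 mol%), Mn powder, Et3N·HCl, DMPU, rt. Trivalent titanium opens the epoxide to the secondary β-titanoxy radical at the internal carbon. The arylnickel species formed from zerovalent nickel and the C–Br bond captures it and closes the five-membered ring. The C2 centre is untouched and the trans isomer is expected to dominate, but C3 is no longer set stereospecifically, so a minor cis isomer would have to be separated. No new isolated compound arises on this path (F0).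

**Step 13 (acid cyclisation).** Ring B is a resorcinol-type arene, so Friedel–Crafts capture of the benzylic cation (an aryltetralin) can compete each time the product re-ionises under acid. The fallback sets out from 23 and comes back at 24. Silylate the three primary hydroxyls (TBSCl 3.3 equiv, imidazole, DMF, 0 °C) to give the tris-silyl ether F4. Treat F4 with MsCl/Et3N (CH2Cl2, −20 °C). The benzylic mesylate ionises once under basic buffer; the silyloxy oxygen four atoms away closes the ring and loses its silyl group, giving the bis-silyl tetrahydrofuran F5. No acid is present to re-open the product. TBAF (THF, rt) then gives 24.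

## Further compounds

F1 | step 10 | (4S,5S)-4-{2-[(2S,3R)-2-[4-(benzyloxy)-3-methoxyphenyl]-3-(hydroxymethyl)-4-methoxy-2,3-dihydro-1-benzofuran-6-yl]-1,3-dithian-2-yl}-5-{[(1S,2R,5S)-menthyl]oxy}oxolan-2-one | O=C1O[C@H](O[C@H]2C[C@@H](C)CC[C@@H]2C(C)C)[C@@H](C2(SCCCS2)c2cc(OC)c3c(c2)O[C@H](c2ccc(OCc4ccccc4)c(OC)c2)[C@H]3CO)C1
F2 | step 10 | (4S,5S)-4-{[(2S,3R)-2-[4-(benzyloxy)-3-methoxyphenyl]-3-(hydroxymethyl)-4-methoxy-2,3-dihydro-1-benzofuran-6-yl]methyl}-5-{[(1S,2R,5S)-menthyl]oxy}oxolan-2-one | O=C1O[C@H](O[C@H]2C[C@@H](C)CC[C@@H]2C(C)C)[C@@H](Cc2cc(OC)c3c(c2)O[C@H](c2ccc(OCc4ccccc4)c(OC)c2)[C@H]3CO)C1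
F3 | step 10 | (3R,4S,5S)-3-{[3-(benzyloxy)-4-methoxyphenyl](hydroxy)methyl}-4-{[(2S,3R)-2-[4-(benzyloxy)-3-methoxyphenyl]-3-(hydroxymethyl)-4-methoxy-2,3-dihydro-1-benzofuran-6-yl]methyl}-5-{[(1S,2R,5S)-menthyl]oxy}oxolan-2-one (both carbinol epimers) | O=C1O[C@H](O[C@H]2C[C@@H](C)CC[C@@H]2C(C)C)[C@@H](Cc2cc(OC)c3c(c2)O[C@H](c2ccc(OCc4ccccc4)c(OC)c2)[C@H]3CO)[C@@H]1C(O)c1ccc(OC)c(OCc2ccccc2)c1
F0 | step 8 | none | none
F4 | step 13 | tris(tert-butyldimethylsilyl) ether of 23 at its three primary hydroxyls, benzylic OH free | CC(C)(C)[Si](C)(C)OC[C@@H](Cc1cc(OC)c2c(c1)O[C@H](c1ccc(OCc3ccccc3)c(OC)c1)[C@H]2CO[Si](C)(C)C(C)(C)C)[C@@H](CO[Si](C)(C)C(C)(C)C)C(O)c1ccc(OC)c(OCc2ccccc2)c1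
F5 | step 13 | bis(tert-butyldimethylsilyl) ether of 24 at both hydroxymethyl groups | COc1ccc([C@@H]2OC[C@@H](Cc3cc(OC)c4c(c3)O[C@H](c3ccc(OCc5ccccc5)c(OC)c3)[C@H]4CO[Si](C)(C)C(C)(C)C)[C@H]2CO[Si](C)(C)C(C)(C)C)cc1OCc1ccccc1
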